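**Plan**

1. Retrosynthesis: after removal of fifteen benzyl ethers, the upper pyran ring (ring C) is cut at C2–C3 and O1–C2 and the interflavan bond C4(upper)–C8(ring D) is cut in the same operation, giving aldehyde 9 and (Z)-enol gallate 16. Compound 9 is cut at the ester on O3 of the lower unit and at the ring B–O–ring G diaryl ether; 16 is cut at the enol ester C–O bond (arylalkyne + gallic acid).
2. Forward: diaryl ether (Ullmann), then ester with benzylated (−)-epigallocatechin, gives 9; arylalkyne to (Z)-enol gallate gives 16. In one flask ring C then closes at C2–C3 (Prins) and the 16-membered ring closes at C4–C8 (Friedel–Crafts). Hydrogenolysis ends the route.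
3. Enabling feature: C4 of ring C is benzylic to the 5,7-dioxygenated ring A that carries O1, and C2 lies between O1 and ring B at the aldehyde oxidation level. A C3=C4 styrene attacked at C3 by an O1=C2 oxocarbenium carbon therefore gives the phloroglucinol-stabilised flavan-4-yl cation, which C8 of ring D captures.
4. Stereochemistry: the lower unit (2R,3R) comes from (−)-epigallocatechin. The upper 2,3-cis relationship comes from the Z-enol ester in a chair Prins transition state, and 3,4-trans from capture anti to the participating 3-O-gallate. The absolute sense of the upper unit is expected to be relayed from the lower unit through the ring G tether in the macrocyclising capture; this is the least secure point of the plan.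

Key step: step 12

Remark: rings are called A/C/B (upper unit: benzo, pyran, pendant aryl), D/F/E (lower unit, same order), G (bridging galloyl ring) and H (upper gallate ring), with flavan numbering inside each unit; compounds 1, 3, 7, 10 and 14 are taken as purchased.

**Route**

Step 1
Reactants: 1 methyl gallate
Product: 2 methyl 3,4-bis(benzyloxy)-5-hydroxybenzoate
Conditions: BnBr (2.05 equiv), K2CO3 (2.2 equiv), DMF, 0 °C to rt
Reagents that add atoms: benzyl bromide, BrCc1ccccc1
Why: Williamson etherification in which the 4-OH (para to the ester, most acidic) reacts first and either of the two equivalent 3/5-OH groups then gives the same 3,4-dibenzyl ether, which is separated from mono- and tribenzyl ethers by chromatography.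

Step 2
Reactants: 3 3,4,5-tris(benzyloxy)benzaldehyde
Product: 4 2-bromo-3,4,5-tris(benzyloxy)benzaldehyde
Conditions: NBS (1.05 equiv), MeCN, rt, dark
Reagents that add atoms: N-bromosuccinimide, O=C1CCC(=O)N1Br
Why: Electrophilic aromatic bromination at C2/C6, the only free and equivalent positions, which are activated ortho/para by the benzyloxy groups as in the bromination of other 3,4,5-trialkoxybenzaldehydes.

Step 3
Reactants: 2 methyl 3,4-bis(benzyloxy)-5-hydroxybenzoate; 4 2-bromo-3,4,5-tris(benzyloxy)benzaldehyde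
Product: 5 methyl 3,4-bis(benzyloxy)-5-[4,5,6-tris(benzyloxy)-2-formylphenoxy]benzoate
Conditions: CuI (10 mol %), N,N-dimethylglycine hydrochloride (30 mol %), Cs2CO3 (2 equiv), 1,4-dioxane, 100 °C
Reagents that add atoms: none
Why: Ullmann diaryl ether coupling in which the ortho-formyl group activates the C–Br bond toward the copper phenoxide, the same type of coupling that joins 2-bromo-3,4,5-trialkoxybenzoyl compounds to 3-hydroxybenzoates.

Step 4
Reactants: 5 methyl 3,4-bis(benzyloxy)-5-[4,5,6-tris(benzyloxy)-2-formylphenoxy]benzoate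
Product: 6 3,4-bis(benzyloxy)-5-[4,5,6-tris(benzyloxy)-2-formylphenoxy]benzoic acid
Conditions: LiOH·H2O (3 equiv), THF/MeOH/H2O, rt; then 1 M HCl
Reagents that add atoms: lithium hydroxide, [Li+].[OH-]
Why: Saponification of the methyl ester; the aldehyde has no α-hydrogen and the diaryl and benzyl ethers are inert to hydroxide at room temperature.

Step 5
Reactants: 7 (−)-epigallocatechin, (2R,3R)
Product: 8 (2R,3R)-5,7-bis(benzyloxy)-2-[3,4,5-tris(benzyloxy)phenyl]chroman-3-ol (penta-O-benzyl-epigallocatechin, free 3-OH)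
Conditions: BnBr (5.5 equiv), K2CO3 (6 equiv), DMF, −10 °C to rt, argon
Reagents that add atoms: benzyl bromide, BrCc1ccccc1
Why: Williamson etherification of the five phenols with carbonate, which leaves the secondary 3-OH untouched; low temperature and exclusion of oxygen should protect the pyrogallol ring and avoid base-induced epimerisation at C2, so both chiral-pool stereocentres are kept.

Step 6
Reactants: 6 3,4-bis(benzyloxy)-5-[4,5,6-tris(benzyloxy)-2-formylphenoxy]benzoic acid; 8 penta-O-benzyl-epigallocatechin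
Product: 9 (2R,3R)-5,7-bis(benzyloxy)-2-[3,4,5-tris(benzyloxy)phenyl]chroman-3-yl 3,4-bis(benzyloxy)-5-[4,5,6-tris(benzyloxy)-2-formylphenoxy]benzoate
Conditions: EDC·HCl (1.5 equiv), DMAP (0.5 equiv), CH2Cl2, 0 °C to rt
Reagents that add atoms: none
Why: Steglich esterification, the standard way to acylate the axial 3-OH of benzylated epi-flavan-3-ols with benzyl-protected gallic acids; no stereocentre is touched and the aldehyde is inert.

Step 7
Reactants: 10 2,4,6-trihydroxybenzaldehyde
Product: 11 4,6-bis(benzyloxy)-2-hydroxybenzaldehyde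
Conditions: BnBr (2.05 equiv), K2CO3 (2.1 equiv), DMF, 0 °C to rt
Reagents that add atoms: benzyl bromide, BrCc1ccccc1
Why: Williamson etherification of the 4-OH and one ortho-OH; the remaining ortho-OH is held in a hydrogen bond to the formyl group and should be too weakly nucleophilic to react under these conditions.

Step 8
Reactants: 11 4,6-bis(benzyloxy)-2-hydroxybenzaldehyde
Product: 12 4,6-bis(benzyloxy)-2-(triisopropylsilyloxy)benzaldehyde
Conditions: TIPSOTf (1.2 equiv), 2,6-lutidine (2 equiv), CH2Cl2, 0 °C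
Reagents that add atoms: triisopropylsilyl triflate, CC(C)[Si](OS(=O)(=O)C(F)(F)F)(C(C)C)C(C)C
Why: Silylation of the hydrogen-bonded phenol with the reactive silyl triflate; the TIPS ether should survive strong base and the ruthenium step and keeps the phenol from cyclising onto the alkyne.

Step 9
Reactants: 12 4,6-bis(benzyloxy)-2-(triisopropylsilyloxy)benzaldehyde
Product: 13 [3,5-bis(benzyloxy)-2-ethynylphenoxy]triisopropylsilane
Conditions: TMSCHN2 (1.3 equiv), LiN(iPr)2 (1.3 equiv), THF, −78 °C to rt; aq. NH4Cl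
Reagents that add atoms: (trimethylsilyl)diazomethane, C[Si](C)(C)C=[N+]=[N-]
Why: Colvin rearrangement (addition of lithiated TMS-diazomethane, Peterson elimination, loss of N2 and 1,2-shift) gives the terminal alkyne without the methoxide that an Ohira–Bestmann reaction would bring to the aryl silyl ether.

Step 10
Reactants: 13 [3,5-bis(benzyloxy)-2-ethynylphenoxy]triisopropylsilane; 14 3,4,5-tris(benzyloxy)benzoic acid
Product: 15 (Z)-2-[2,4-bis(benzyloxy)-6-(triisopropylsilyloxy)phenyl]ethenyl 3,4,5-tris(benzyloxy)benzoate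
Conditions: [RuCl2(p-cymene)]2 (2.5 mol %), P(4-ClC6H4)3 (7.5 mol %), DMAP (10 mol %), toluene, 60 °C
Reagents that add atoms: none
Why: Ruthenium-catalysed anti-Markovnikov addition of a carboxylic acid to a terminal alkyne through a ruthenium vinylidene, which should give the (Z)-enol ester that later fixes the 2,3-cis relationship.

Step 11
Reactants: 15 (Z)-enol gallate TIPS ether
Product: 16 (Z)-2-[2,4-bis(benzyloxy)-6-hydroxyphenyl]ethenyl 3,4,5-tris(benzyloxy)benzoate
Conditions: TBAF (1.1 equiv), AcOH (1.5 equiv), THF, 0 °C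
Reagents that add atoms: none
Why: Fluoride cleavage of the aryl silyl ether; acetic acid keeps the liberated phenol protonated, which should prevent acyl transfer from the neighbouring enol ester and loss of the Z geometry.

Step 12
Reactants: 9 aldehyde ester of the lower unit; 16 (Z)-enol gallate phenol
Product: 20 pentadeca-O-benzyl macrocycle (all fifteen phenols of the target as benzyl ethers; upper unit 2R,3R,4R; lower unit 2R,3R), via silyl ether 17 (not isolated), via oxocarbenium triflate 18 (not isolated), via flavan-4-yl cation triflate 19 (not isolated)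
Conditions: 16 (1.2 equiv), TMSOTf (1.1 equiv), 2,6-di-tert-butyl-4-methylpyridine (2.5 equiv), 4 Å MS, CH2Cl2, −78 °C; then 9 and TMSOTf (1.1 equiv) by syringe pump to 3 mM, −78 to −40 °C; Et3N quench
Reagents that add atoms: none
Why: Proposed new method: TMSOTf silylates phenol 16 to 17, which condenses with the TMSOTf-activated aldehyde of 9 to the O-aryl oxocarbenium ion 18 (the first half of a Noyori acetalisation), and C3 of the (Z)-enol ester, the β-carbon of a 2,4,6-trioxygenated styrene, attacks C2 because the charge then arrives at C4 as a phloroglucinol-stabilised benzylic cation, which should outweigh the weak enol-ester polarisation; the closest known reactions are the tandem Prins/Friedel–Crafts cyclisation of oxocarbenium ions and the TMSOTf-promoted 4→8 coupling of flavan-4-yl cations with benzylated flavan-3-ols. Ring C closes 6-endo-trig through a chair-like transition state with the C2 aryl group equatorial, so the Z geometry places the C3 gallate axial and fixes the 2,3-cis relationship. Cation 19 is bridged on its α-face by the gallate carbonyl (1,3-dioxolan-2-ylium), and C8 of the tethered ring D attacks C4 from the β-face in a 16-membered Friedel–Crafts ring closure, which sets the 3,4-trans (4R) centre. The absolute sense of C2/C3 is not set by 18 alone; it is expected to be selected in this capture, because only the (2R,3R)-cation should offer its C4 β-face to C8 of ring D held by the (2R,3R)-ester tether, the other cation being left to revert or to be lost. The step needs union of the partners through oxygen before carbon (pre-silylation and the hindered base, which also suppresses protonation of the styrene and loss of Z geometry), attack by C8 and not C6 of ring D (C8 is the intrinsically more nucleophilic site and the one the O3 tether points toward), and high dilution against intermolecular capture.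

Step 13
Reactants: 20 pentadeca-O-benzyl macrocycle
Product: 21 CNP0601265.1 (target)
Conditions: H2 (1 atm), Pd(OH)2/C, THF/MeOH 1:1, rt; filtration under argon
Reagents that add atoms: none
Why: Hydrogenolysis of the fifteen benzyl aryl ethers, the standard last step for benzyl-protected proanthocyanidin gallates; the esters, the diaryl ether, the C2–O1 ethers and the C4–C8 bond should survive and no stereocentre is affected.

**Compound list**

1 | methyl gallate (methyl 3,4,5-trihydroxybenzoate) | COC(=O)c1cc(O)c(O)c(O)c1 | starting material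
2 | methyl 3,4-bis(benzyloxy)-5-hydroxybenzoate | COC(=O)c1cc(O)c(OCc2ccccc2)c(OCc2ccccc2)c1 | intermediate
3 | 3,4,5-tris(benzyloxy)benzaldehyde | O=Cc1cc(OCc2ccccc2)c(OCc2ccccc2)c(OCc2ccccc2)c1 | starting material
4 | 2-bromo-3,4,5-tris(benzyloxy)benzaldehyde | O=Cc1cc(OCc2ccccc2)c(OCc2ccccc2)c(OCc2ccccc2)c1Br | intermediate
5 | methyl 3,4-bis(benzyloxy)-5-[4,5,6-tris(benzyloxy)-2-formylphenoxy]benzoate | COC(=O)c1cc(OCc2ccccc2)c(OCc2ccccc2)c(Oc2c(C=O)cc(OCc3ccccc3)c(OCc3ccccc3)c2OCc2ccccc2)c1 | intermediate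
6 | 3,4-bis(benzyloxy)-5-[4,5,6-tris(benzyloxy)-2-formylphenoxy]benzoic acid | OC(=O)c1cc(OCc2ccccc2)c(OCc2ccccc2)c(Oc2c(C=O)cc(OCc3ccccc3)c(OCc3ccccc3)c2OCc2ccccc2)c1 | intermediate
7 | (−)-epigallocatechin, (2R,3R) | O[C@@H]1Cc2c(O)cc(O)cc2O[C@@H]1c1cc(O)c(O)c(O)c1 | starting material
8 | (2R,3R)-5,7-bis(benzyloxy)-2-[3,4,5-tris(benzyloxy)phenyl]chroman-3-ol | O[C@@H]1Cc2c(OCc3ccccc3)cc(OCc3ccccc3)cc2O[C@@H]1c1cc(OCc2ccccc2)c(OCc2ccccc2)c(OCc2ccccc2)c1 | intermediate
9 | (2R,3R)-5,7-bis(benzyloxy)-2-[3,4,5-tris(benzyloxy)phenyl]chroman-3-yl 3,4-bis(benzyloxy)-5-[4,5,6-tris(benzyloxy)-2-formylphenoxy]benzoate | O=Cc1cc(OCc2ccccc2)c(OCc2ccccc2)c(OCc2ccccc2)c1Oc1cc(cc(OCc2ccccc2)c1OCc1ccccc1)C(=O)O[C@@H]1Cc2c(OCc3ccccc3)cc(OCc3ccccc3)cc2O[C@@H]1c1cc(OCc2ccccc2)c(OCc2ccccc2)c(OCc2ccccc2)c1 | intermediate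
10 | 2,4,6-trihydroxybenzaldehyde | O=Cc1c(O)cc(O)cc1O | starting material
11 | 4,6-bis(benzyloxy)-2-hydroxybenzaldehyde | O=Cc1c(O)cc(OCc2ccccc2)cc1OCc1ccccc1 | intermediate
12 | 4,6-bis(benzyloxy)-2-(triisopropylsilyloxy)benzaldehyde | O=Cc1c(O[Si](C(C)C)(C(C)C)C(C)C)cc(OCc2ccccc2)cc1OCc1ccccc1 | intermediate
13 | [3,5-bis(benzyloxy)-2-ethynylphenoxy]triisopropylsilane | C#Cc1c(O[Si](C(C)C)(C(C)C)C(C)C)cc(OCc2ccccc2)cc1OCc1ccccc1 | intermediate
14 | 3,4,5-tris(benzyloxy)benzoic acid | OC(=O)c1cc(OCc2ccccc2)c(OCc2ccccc2)c(OCc2ccccc2)c1 | starting material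
15 | (Z)-2-[2,4-bis(benzyloxy)-6-(triisopropylsilyloxy)phenyl]ethenyl 3,4,5-tris(benzyloxy)benzoate | O=C(O/C=C\c1c(O[Si](C(C)C)(C(C)C)C(C)C)cc(OCc2ccccc2)cc1OCc1ccccc1)c1cc(OCc2ccccc2)c(OCc2ccccc2)c(OCc2ccccc2)c1 | intermediate
16 | (Z)-2-[2,4-bis(benzyloxy)-6-hydroxyphenyl]ethenyl 3,4,5-tris(benzyloxy)benzoate | O=C(O/C=C\c1c(O)cc(OCc2ccccc2)cc1OCc1ccccc1)c1cc(OCc2ccccc2)c(OCc2ccccc2)c(OCc2ccccc2)c1 | intermediate
17 | (Z)-2-[2,4-bis(benzyloxy)-6-(trimethylsilyloxy)phenyl]ethenyl 3,4,5-tris(benzyloxy)benzoate (not isolated) | O=C(O/C=C\c1c(O[Si](C)(C)C)cc(OCc2ccccc2)cc1OCc1ccccc1)c1cc(OCc2ccccc2)c(OCc2ccccc2)c(OCc2ccccc2)c1 | intermediate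
18 | O-aryl oxocarbenium triflate: O1 of ring A doubly bonded to the former formyl carbon (C2) of 9, (Z)-enol gallate ortho to O1 (not isolated) | O=C(O/C=C\c1c([O+]=Cc2cc(OCc3ccccc3)c(OCc3ccccc3)c(OCc3ccccc3)c2Oc2cc(cc(OCc3ccccc3)c2OCc2ccccc2)C(=O)O[C@@H]2Cc3c(OCc4ccccc4)cc(OCc4ccccc4)cc3O[C@@H]2c2cc(OCc3ccccc3)c(OCc3ccccc3)c(OCc3ccccc3)c2)cc(OCc2ccccc2)cc1OCc1ccccc1)c1cc(OCc2ccccc2)c(OCc2ccccc2)c(OCc2ccccc2)c1.[O-]S(=O)(=O)C(F)(F)F | intermediate
19 | (2R,3R)-3-(tri-O-benzylgalloyloxy)flavan-4-yl cation triflate: ring C closed, C4 cationic, lower unit attached only through the ring G ester (not isolated) | O=C(O[C@@H]1[CH+]c2c(OCc3ccccc3)cc(OCc3ccccc3)cc2O[C@@H]1c1cc(OCc2ccccc2)c(OCc2ccccc2)c(OCc2ccccc2)c1Oc1cc(cc(OCc2ccccc2)c1OCc1ccccc1)C(=O)O[C@@H]1Cc2c(OCc3ccccc3)cc(OCc3ccccc3)cc2O[C@@H]1c1cc(OCc2ccccc2)c(OCc2ccccc2)c(OCc2ccccc2)c1)c1cc(OCc2ccccc2)c(OCc2ccccc2)c(OCc2ccccc2)c1.[O-]S(=O)(=O)C(F)(F)F | intermediate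
20 | pentadeca-O-benzyl ether of 21: (2R,3R,4R) upper unit joined C4→C8 to the (2R,3R) lower unit, ring G ester on O3 of the lower unit and ether-linked through its 3-oxygen to C2 of ring B, tri-O-benzylgallate on O3 of the upper unit | O=C(O[C@@H]1[C@@H]2c3c(OCc4ccccc4)cc(OCc4ccccc4)cc3O[C@@H]1c1cc(OCc4ccccc4)c(OCc4ccccc4)c(OCc4ccccc4)c1Oc1cc(cc(OCc4ccccc4)c1OCc1ccccc1)C(=O)O[C@@H]1Cc3c(OCc4ccccc4)cc(OCc4ccccc4)c2c3O[C@@H]1c1cc(OCc3ccccc3)c(OCc3ccccc3)c(OCc3ccccc3)c1)c1cc(OCc2ccccc2)c(OCc2ccccc2)c(OCc2ccccc2)c1 | intermediate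
21 | CNP0601265.1: epigallocatechin 3-O-gallate-(4β→8)-epigallocatechin whose lower 3-O-galloyl ring is ether-linked through its 3-oxygen to C2 of the upper ring B | O=C(O[C@@H]1[C@@H]2c3c(O)cc(O)cc3O[C@@H]1c1cc(O)c(O)c(O)c1Oc1cc(cc(O)c1O)C(=O)O[C@@H]1Cc3c(O)cc(O)c2c3O[C@@H]1c1cc(O)c(O)c(O)c1)c1cc(O)c(O)c(O)c1 | target

**Totals and risks**

Total step count: 13. Longest linear sequence: 7 steps (10 → 11 → 12 → 13 → 15 → 16 → 20 → 21).

Steps most likely to fail:

First, step 12 (the proposed new method). What may go wrong: poor facial selectivity of the Prins closure with respect to the remote stereocentres of the lower unit; union of 9 and 17 through carbon (styrene C3 or ring D attacking the activated aldehyde) before the O-aryl oxocarbenium ion forms; or isomerisation of the Z-enol ester before closure. The fallback uses known reaction types, closes ring C at C4–C4a under reagent control, sets out from 5 (with 14 and 8) and comes back to the route at 20. Vinylmagnesium bromide (CH2=CHMgBr, THF, −78 °C) adds to the aldehyde of 5 to give the racemic allylic alcohol F1. Sharpless kinetic resolution (Ti(OiPr)4, L-(+)-diisopropyl tartrate, t-BuOOH, 4 Å MS, CH2Cl2, −20 °C) epoxidises the fast-reacting enantiomer to the erythro epoxy alcohol F2. Mitsunobu etherification with purchased 3,5-bis(benzyloxy)phenol (PPh3, DIAD, toluene, 0 °C) inverts the carbinol carbon and gives the aryl ether F3. Lewis-acid epoxide–arene Friedel–Crafts cyclisation (BF3·OEt2, CH2Cl2, −40 °C) at the terminal epoxide carbon closes the pyran ring to the 2,3-cis-flavan-3-ol F4. DDQ with 2-ethoxyethanol (CH2Cl2, rt) oxidises C4 to the 4β-(2-ethoxyethoxy) ether F5, and Steglich esterification with 14 gives the gallate F6. Me3SnOH (1,2-dichloroethane, 80 °C) cleaves the methyl ester alone to the acid F7, and EDC·HCl/DMAP couples it with alcohol 8 to the ester F8. TMSOTf (CH2Cl2, −78 °C, 2 mM) then ionises C4 of F8, and C8 of ring D should close the 16-membered ring with the 3,4-trans selectivity known for 3-O-acyl flavan-4-yl cations, giving 20.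

Second, step 10. What may go wrong: on this doubly ortho-substituted arylalkyne the ruthenium vinylidene addition may be slow, may give the Markovnikov (geminal) enol ester, or may give poor Z/E control. The fallback sets out from 13 and comes back at 15: trans-hydroboration of 13 (pinacolborane, [RhCl(cod)]2, P(iPr)3, Et3N, cyclohexane, rt) should give the (Z)-alkenylboronate F9, and the C–O bond is then made with retention of geometry by Chan–Lam coupling with acid 14 (Cu(OAc)2, Et3N, 4 Å MS, air, CH2Cl2, rt).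

Third, step 3. What may go wrong: the copper-catalysed displacement may stall on the doubly ortho-substituted bromide, with hydrodebromination or decomposition of the aldehyde at 100 °C. The fallback sets out from 4 and comes back at 5 and reverses the polarity of the aryl partner: Miyaura borylation of 4 (bis(pinacolato)diboron, PdCl2(dppf), KOAc, 1,4-dioxane, 80 °C) gives the arylboronate F10, which is coupled with phenol 2 under Chan–Evans–Lam conditions (Cu(OAc)2, pyridine, 4 Å MS, air, CH2Cl2, rt).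

**Further compounds**

F1 | step 12 | methyl 3,4-bis(benzyloxy)-5-[4,5,6-tris(benzyloxy)-2-(1-hydroxyprop-2-en-1-yl)phenoxy]benzoate (racemic) | COC(=O)c1cc(OCc2ccccc2)c(OCc2ccccc2)c(Oc2c(C(O)C=C)cc(OCc3ccccc3)c(OCc3ccccc3)c2OCc2ccccc2)c1
F2 | step 12 | methyl 3,4-bis(benzyloxy)-5-{4,5,6-tris(benzyloxy)-2-[(S)-hydroxy((R)-oxiran-2-yl)methyl]phenoxy}benzoate | COC(=O)c1cc(OCc2ccccc2)c(OCc2ccccc2)c(Oc2c([C@H](O)[C@H]3CO3)cc(OCc3ccccc3)c(OCc3ccccc3)c2OCc2ccccc2)c1
F3 | step 12 | methyl 3,4-bis(benzyloxy)-5-{4,5,6-tris(benzyloxy)-2-[(R)-[3,5-bis(benzyloxy)phenoxy]((R)-oxiran-2-yl)methyl]phenoxy}benzoate | COC(=O)c1cc(OCc2ccccc2)c(OCc2ccccc2)c(Oc2c([C@@H](Oc3cc(OCc4ccccc4)cc(OCc4ccccc4)c3)[C@H]3CO3)cc(OCc3ccccc3)c(OCc3ccccc3)c2OCc2ccccc2)c1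
F4 | step 12 | methyl 3,4-bis(benzyloxy)-5-{4,5,6-tris(benzyloxy)-2-[(2R,3R)-5,7-bis(benzyloxy)-3-hydroxychroman-2-yl]phenoxy}benzoate | O[C@@H]1Cc2c(OCc3ccccc3)cc(OCc3ccccc3)cc2O[C@@H]1c1cc(OCc2ccccc2)c(OCc2ccccc2)c(OCc2ccccc2)c1Oc1cc(cc(OCc2ccccc2)c1OCc1ccccc1)C(=O)OC
F5 | step 12 | 4β-(2-ethoxyethoxy) derivative of F4 (2,3-cis, 3,4-trans, free 3-OH) | O[C@@H]1[C@@H](OCCOCC)c2c(OCc3ccccc3)cc(OCc3ccccc3)cc2O[C@@H]1c1cc(OCc2ccccc2)c(OCc2ccccc2)c(OCc2ccccc2)c1Oc1cc(cc(OCc2ccccc2)c1OCc1ccccc1)C(=O)OC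
F6 | step 12 | 3-O-[3,4,5-tris(benzyloxy)benzoyl] ester of F5 | O=C(O[C@@H]1[C@@H](OCCOCC)c2c(OCc3ccccc3)cc(OCc3ccccc3)cc2O[C@@H]1c1cc(OCc2ccccc2)c(OCc2ccccc2)c(OCc2ccccc2)c1Oc1cc(cc(OCc2ccccc2)c1OCc1ccccc1)C(=O)OC)c1cc(OCc2ccccc2)c(OCc2ccccc2)c(OCc2ccccc2)c1
F7 | step 12 | carboxylic acid from F6 (ring G CO2H) | O=C(O[C@@H]1[C@@H](OCCOCC)c2c(OCc3ccccc3)cc(OCc3ccccc3)cc2O[C@@H]1c1cc(OCc2ccccc2)c(OCc2ccccc2)c(OCc2ccccc2)c1Oc1cc(cc(OCc2ccccc2)c1OCc1ccccc1)C(=O)O)c1cc(OCc2ccccc2)c(OCc2ccccc2)c(OCc2ccccc2)c1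
F8 | step 12 | ester of F7 with the 3-OH of 8 | O=C(O[C@@H]1[C@@H](OCCOCC)c2c(OCc3ccccc3)cc(OCc3ccccc3)cc2O[C@@H]1c1cc(OCc2ccccc2)c(OCc2ccccc2)c(OCc2ccccc2)c1Oc1cc(cc(OCc2ccccc2)c1OCc1ccccc1)C(=O)O[C@@H]1Cc2c(OCc3ccccc3)cc(OCc3ccccc3)cc2O[C@@H]1c1cc(OCc2ccccc2)c(OCc2ccccc2)c(OCc2ccccc2)c1)c1cc(OCc2ccccc2)c(OCc2ccccc2)c(OCc2ccccc2)c1
F9 | step 10 | (Z)-2-{2-[2,4-bis(benzyloxy)-6-(triisopropylsilyloxy)phenyl]ethenyl}-4,4,5,5-tetramethyl-1,3,2-dioxaborolane | CC1(C)OB(/C=C\c2c(O[Si](C(C)C)(C(C)C)C(C)C)cc(OCc3ccccc3)cc2OCc2ccccc2)OC1(C)C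
F10 | step 3 | 3,4,5-tris(benzyloxy)-2-(4,4,5,5-tetramethyl-1,3,2-dioxaborolan-2-yl)benzaldehyde | O=Cc1cc(OCc2ccccc2)c(OCc2ccccc2)c(OCc2ccccc2)c1B1OC(C)(C)C(C)(C)O1
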